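**Retrosynthetic overview** (chain numbered C1 at the isopropylidene end to C24 at the isopropenyl end; oxirane = C10–C11)
1. Cut C8–C9 and C16–C17 (both sp3–sp3): right-arm bromide (C1–C8) + mono-epoxidised C9–C16 core + left-arm bromide (C17–C24).
2. The oxirane, the only ring, is made first, on the core alone: Shi mono-epoxidation of C2-symmetric (2E,6E)-2,7-dimethylocta-2,6-diene-1,8-diol (from butane-1,4-diol by Swern/Wittig, then i-Bu2AlH).
3. Each CH(CH3)–C(=CH2) unit (C7, C18, C22) comes from a chiral phosphoric acid-catalysed allylboration of formaldehyde (new) on a 2-substituted but-2-enylboronate, made by Pd-catalysed 1,4-hydroboration of isoprene, myrcene or the left-arm diene.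
4. The left-arm diene comes from isoprenylpotassium and the tosylate of the first allylboration product (C20–C21 bond).

Assumption: the facial sense of the new allylboration is assigned from the chair that (R)-configured phosphoric acids favour with ordinary aldehydes; if it proves opposite, the antipodal acid is used at each of its three uses.

**Step 1**
Reactants: 1 isoprene (2-methylbuta-1,3-diene)
Product: 3 (Z)-4,4,5,5-tetramethyl-2-(2-methylbut-2-en-1-yl)-1,3,2-dioxaborolane, via catechol boronate 2 (not isolated)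
Conditions: catecholborane, Pd(PPh3)4 (2 mol %), benzene, rt; then pinacol, rt
Reagents that add atoms: catecholborane (B1Oc2ccccc2O1), pinacol (CC(C)(O)C(C)(C)O)
Why: Pd-catalysed 1,4-hydroboration of the s-cis diene puts H on the unsubstituted vinyl terminus and boron on the other CH2, so CH3 and CH2B end up cis (Z), and transesterification gives the stable pinacol ester; no stereocentre.

**Step 2**
Reactants: 3; 4 formaldehyde (monomer, cracked from paraformaldehyde)
Product: 6 (R)-2,3-dimethylbut-3-en-1-ol, via borate ester 5 (not isolated)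
Conditions: CH2O (1 M in THF, slow addition), (S)-TRIP [(S)-3,3′-bis(2,4,6-triisopropylphenyl)-1,1′-binaphthyl-2,2′-diyl hydrogen phosphate, 5 mol %], 4 Å MS, toluene, −40 °C; aq. NaHCO3
Reagents that add atoms: none
Why: Proposed new method: chiral phosphoric acid-catalysed allylboration with formaldehyde as the electrophile, so that the only stereocentre is the γ-carbon of the allyl unit; the acid hydrogen-bonds to the pseudoaxial boronate oxygen and a formyl C–H of the closed six-membered chair (γ-methyl axial) and selects one of the two enantiomeric chairs, and the SE2′ transposition gives the 1,1-disubstituted alkene; the closest known reaction is the phosphoric acid-catalysed allyl- and crotylboration of aldehydes with pinacol boronates, which to my knowledge has not been shown with formaldehyde to set a stereocentre on the allyl fragment alone.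

**Step 3**
Reactants: 6
Product: 7 (R)-2,3-dimethylbut-3-en-1-yl 4-methylbenzenesulfonate
Conditions: TsCl, Et3N, DMAP (cat.), CH2Cl2, 0 °C
Reagents that add atoms: 4-methylbenzenesulfonyl chloride (Cc1ccc(cc1)S(=O)(=O)Cl)
Why: O-sulfonylation of a primary alcohol; the stereocentre is not touched.

**Step 4**
Reactants: 1 isoprene; 7
Product: 9 (S)-2,3-dimethyl-6-methylideneocta-1,7-diene, via isoprenylpotassium 8 (not isolated)
Conditions: isoprene (1.3 equiv), lithium 2,2,6,6-tetramethylpiperidide (LiTMP), KOt-Bu, THF/hexane, −78 °C; then 7, −78 → −30 °C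
Reagents that add atoms: none
Why: superbase metalation of the isoprene methyl gives the 2-vinylallyl anion whose two CH2 termini are equivalent, so SN2 alkylation by the primary tosylate can only give the 2-substituted butadiene; the stereocentre is β to the reacting carbon and is retained.

**Step 5**
Reactants: 9
Product: 11 2-[(2E,5S)-2-ethylidene-5,6-dimethylhept-6-en-1-yl]-4,4,5,5-tetramethyl-1,3,2-dioxaborolane, via catechol boronate 10 (not isolated)
Conditions: catecholborane, Pd(PPh3)4 (2 mol %), benzene, rt; then pinacol, rt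
Reagents that add atoms: catecholborane (B1Oc2ccccc2O1), pinacol (CC(C)(O)C(C)(C)O)
Why: Pd-catalysed 1,4-hydroboration as in step 1 (myrcene-type substrate); only the conjugated diene reacts, the isolated isopropenyl group is inert, and CH3 and CH2B are again cis.

**Step 6**
Reactants: 11; 4 formaldehyde
Product: 13 (2S,6S)-2,6,7-trimethyl-3-methylideneoct-7-en-1-ol, via borate ester 12 (not isolated)
Conditions: CH2O (1 M in THF, slow addition), (R)-TRIP (5 mol %), 4 Å MS, toluene, −40 °C; aq. NaHCO3
Reagents that add atoms: none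
Why: Proposed new method: the same phosphoric acid-catalysed formaldehyde allylboration as in step 2, run with the antipodal acid so that the opposite chair sets C2 as S under catalyst control (the existing centre is four bonds away); closest known reaction: phosphoric acid-catalysed crotylboration of aldehydes.

**Step 7**
Reactants: 13
Product: 14 (3S,7S)-8-bromo-2,3,7-trimethyl-6-methylideneoct-1-ene
Conditions: CBr4, PPh3, CH2Cl2, 0 °C
Reagents that add atoms: carbon tetrabromide (BrC(Br)(Br)Br)
Why: Appel bromination of a primary alcohol under neutral conditions; no stereocentre reacts.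

**Step 8**
Reactants: 15 myrcene (7-methyl-3-methylideneocta-1,6-diene)
Product: 17 2-[(2E)-2-ethylidene-6-methylhept-5-en-1-yl]-4,4,5,5-tetramethyl-1,3,2-dioxaborolane, via catechol boronate 16 (not isolated)
Conditions: catecholborane, Pd(PPh3)4 (2 mol %), benzene, rt; then pinacol, rt
Reagents that add atoms: catecholborane (B1Oc2ccccc2O1), pinacol (CC(C)(O)C(C)(C)O)
Why: Pd-catalysed 1,4-hydroboration of the diene unit of myrcene with boron at the CH2 next to the substituted carbon; the trisubstituted alkene does not react.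

**Step 9**
Reactants: 17; 4 formaldehyde
Product: 19 (S)-2,7-dimethyl-3-methylideneoct-6-en-1-ol, via borate ester 18 (not isolated)
Conditions: CH2O (1 M in THF, slow addition), (R)-TRIP (5 mol %), 4 Å MS, toluene, −40 °C; aq. NaHCO3
Reagents that add atoms: none
Why: Proposed new method: the same phosphoric acid-catalysed formaldehyde allylboration as in step 2, the acid selecting the chair that gives the S alcohol (the later C7 centre) and the exocyclic methylene by SE2′ transposition; closest known reaction: phosphoric acid-catalysed crotylboration of aldehydes.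

**Step 10**
Reactants: 19
Product: 20 (S)-8-bromo-2,7-dimethyl-6-methylideneoct-2-ene
Conditions: CBr4, PPh3, CH2Cl2, 0 °C
Reagents that add atoms: carbon tetrabromide (BrC(Br)(Br)Br)
Why: Appel bromination of the primary alcohol; the stereocentre is not involved.

**Step 11**
Reactants: 21 butane-1,4-diol; 22 (1-ethoxycarbonylethylidene)triphenylphosphorane
Product: 24 diethyl (2E,6E)-2,7-dimethylocta-2,6-dienedioate, via succinaldehyde 23 (not isolated)
Conditions: (COCl)2, DMSO, CH2Cl2, −78 °C; Et3N; then 22 (2.4 equiv), −78 °C → rt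
Reagents that add atoms: none
Why: one-pot Swern oxidation and double Wittig olefination with a stabilised α-methyl ylide, which gives both trisubstituted alkenes E.

**Step 12**
Reactants: 24
Product: 25 (2E,6E)-2,7-dimethylocta-2,6-diene-1,8-diol
Conditions: i-Bu2AlH (4.4 equiv), CH2Cl2, −78 °C; Rochelle salt work-up
Reagents that add atoms: none
Why: 1,2-reduction of both enoates to allylic alcohols without touching the alkenes.

**Step 13**
Reactants: 25
Product: 26 [(2R,3R)-3-[(3E)-5-hydroxy-4-methylpent-3-en-1-yl]-2-methyloxiran-2-yl]methanol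
Conditions: D-fructose-derived Shi ketone (30 mol %), Oxone (2KHSO5·KHSO4·K2SO4; 0.6 equiv KHSO5), K2CO3, Bu4NHSO4, MeCN/dimethoxymethane/aq. buffer pH 10.5, 0 °C; 25 recovered and recycled
Reagents that add atoms: potassium peroxymonosulfate ([K+].[O-]S(=O)(=O)OO)
Why: Shi asymmetric epoxidation; the two alkenes of C2-symmetric 25 are equivalent, so mono-epoxidation gives one compound, and the spiro dioxirane transition state of the D-fructose ketone delivers oxygen to the face that gives the (R,R) trans-epoxide of the E-trisubstituted alkene.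

**Step 14**
Reactants: 26
Product: 27 [(2R,3R)-3-[(3E)-5-bromo-4-methylpent-3-en-1-yl]-2-methyloxiran-2-yl]methanol
Conditions: NBS, Me2S, CH2Cl2, −20 → 0 °C
Reagents that add atoms: N-bromosuccinimide (BrN1C(=O)CCC1=O)
Why: Corey–Kim halogenation without base converts only the allylic alcohol (SN2 of bromide on the allylic alkoxysulfonium), while the epoxy alcohol returns unchanged on work-up.

**Step 15**
Reactants: 14; 27
Product: 30 [(2R,3R)-2-methyl-3-[(3E,7R,11S)-4,7,11,12-tetramethyl-8-methylidenetrideca-3,12-dien-1-yl]oxiran-2-yl]methanol, via Grignard reagent 28 (not isolated), via chloromagnesium alkoxide 29 (not isolated)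
Conditions: 14, Mg, THF, 0 °C (gives 28, 1.3 equiv); 27, i-PrMgCl (1.0 equiv), THF, −78 °C (gives 29); combine, Li2CuCl4 (5 mol %), −78 → −20 °C; aq. NH4Cl
Reagents that add atoms: none
Why: copper-catalysed Grignard coupling with a primary allylic bromide proceeds at the α-carbon (SN2) with retention of the E geometry and far faster than opening of the trisubstituted epoxide, the hydroxyl being masked as its magnesium alkoxide; no stereocentre reacts.

**Step 16**
Reactants: 30
Product: 31 [(2R,3R)-2-methyl-3-[(3E,7R,11S)-4,7,11,12-tetramethyl-8-methylidenetrideca-3,12-dien-1-yl]oxiran-2-yl]methyl trifluoromethanesulfonate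
Conditions: Tf2O, 2,6-lutidine, CH2Cl2, −78 °C; used crude at once
Reagents that add atoms: trifluoromethanesulfonic anhydride (FC(F)(F)S(=O)(=O)OS(=O)(=O)C(F)(F)F)
Why: O-triflation of the epoxy alcohol gives a leaving group reactive enough for substitution at the CH2 next to the quaternary oxirane carbon; the alkenes and epoxide are inert at −78 °C.

**Step 17**
Reactants: 20; 31
Product: 33 (2R,3R)-2-[(3R)-3,8-dimethyl-4-methylidenenon-7-en-1-yl]-2-methyl-3-[(3E,7R,11S)-4,7,11,12-tetramethyl-8-methylidenetrideca-3,12-dien-1-yl]oxirane (CNP0279512.1), via Grignard reagent 32 (not isolated)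
Conditions: 20, Mg, Et2O, 0 °C (gives 32, 2 equiv); CuBr·SMe2 (20 mol %), Et2O, −78 °C; then 31, −78 → −30 °C
Reagents that add atoms: none
Why: copper-catalysed Grignard displacement of a primary triflate (SN2 at C9) is faster than attack on the trisubstituted epoxide and forms the C8–C9 bond; all five stereocentres are remote from the reacting carbon and are retained.

**Compound list**
1 | isoprene (2-methylbuta-1,3-diene) | C=CC(C)=C | starting material
2 | (Z)-2-(2-methylbut-2-en-1-yl)-1,3,2-benzodioxaborole | C/C=C(/C)CB1Oc2ccccc2O1 | intermediate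
3 | (Z)-4,4,5,5-tetramethyl-2-(2-methylbut-2-en-1-yl)-1,3,2-dioxaborolane | C/C=C(/C)CB1OC(C)(C)C(C)(C)O1 | intermediate
4 | formaldehyde | C=O | starting material
5 | (R)-2-[(2,3-dimethylbut-3-en-1-yl)oxy]-4,4,5,5-tetramethyl-1,3,2-dioxaborolane | CC1(C)OB(OC[C@H](C)C(C)=C)OC1(C)C | intermediate
6 | (R)-2,3-dimethylbut-3-en-1-ol | OC[C@H](C)C(C)=C | intermediate
7 | (R)-2,3-dimethylbut-3-en-1-yl 4-methylbenzenesulfonate | Cc1ccc(cc1)S(=O)(=O)OC[C@H](C)C(C)=C | intermediate
8 | (2-methylidenebut-3-en-1-yl)potassium (isoprenylpotassium) | [K+].[CH2-]C(=C)C=C | intermediate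
9 | (S)-2,3-dimethyl-6-methylideneocta-1,7-diene | C=CC(=C)CC[C@H](C)C(C)=C | intermediate
10 | 2-[(2E,5S)-2-ethylidene-5,6-dimethylhept-6-en-1-yl]-1,3,2-benzodioxaborole | C/C=C(/CC[C@H](C)C(C)=C)CB1Oc2ccccc2O1 | intermediate
11 | 2-[(2E,5S)-2-ethylidene-5,6-dimethylhept-6-en-1-yl]-4,4,5,5-tetramethyl-1,3,2-dioxaborolane | C/C=C(/CC[C@H](C)C(C)=C)CB1OC(C)(C)C(C)(C)O1 | intermediate
12 | 4,4,5,5-tetramethyl-2-{[(2S,6S)-2,6,7-trimethyl-3-methylideneoct-7-en-1-yl]oxy}-1,3,2-dioxaborolane | CC1(C)OB(OC[C@@H](C)C(=C)CC[C@H](C)C(C)=C)OC1(C)C | intermediate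
13 | (2S,6S)-2,6,7-trimethyl-3-methylideneoct-7-en-1-ol | OC[C@@H](C)C(=C)CC[C@H](C)C(C)=C | intermediate
14 | (3S,7S)-8-bromo-2,3,7-trimethyl-6-methylideneoct-1-ene | BrC[C@@H](C)C(=C)CC[C@H](C)C(C)=C | intermediate
15 | myrcene (7-methyl-3-methylideneocta-1,6-diene) | C=CC(=C)CCC=C(C)C | starting material
16 | 2-[(2E)-2-ethylidene-6-methylhept-5-en-1-yl]-1,3,2-benzodioxaborole | C/C=C(/CCC=C(C)C)CB1Oc2ccccc2O1 | intermediate
17 | 2-[(2E)-2-ethylidene-6-methylhept-5-en-1-yl]-4,4,5,5-tetramethyl-1,3,2-dioxaborolane | C/C=C(/CCC=C(C)C)CB1OC(C)(C)C(C)(C)O1 | intermediate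
18 | (S)-2-[(2,7-dimethyl-3-methylideneoct-6-en-1-yl)oxy]-4,4,5,5-tetramethyl-1,3,2-dioxaborolane | CC1(C)OB(OC[C@@H](C)C(=C)CCC=C(C)C)OC1(C)C | intermediate
19 | (S)-2,7-dimethyl-3-methylideneoct-6-en-1-ol | OC[C@@H](C)C(=C)CCC=C(C)C | intermediate
20 | (S)-8-bromo-2,7-dimethyl-6-methylideneoct-2-ene | BrC[C@@H](C)C(=C)CCC=C(C)C | intermediate
21 | butane-1,4-diol | OCCCCO | starting material
22 | (1-ethoxycarbonylethylidene)triphenylphosphorane | CCOC(=O)C(C)=P(c1ccccc1)(c1ccccc1)c1ccccc1 | starting material
23 | succinaldehyde (butanedial) | O=CCCC=O | intermediate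
24 | diethyl (2E,6E)-2,7-dimethylocta-2,6-dienedioate | CCOC(=O)/C(C)=C/CC/C=C(C)/C(=O)OCC | intermediate
25 | (2E,6E)-2,7-dimethylocta-2,6-diene-1,8-diol | OC/C(C)=C/CC/C=C(C)/CO | intermediate
26 | [(2R,3R)-3-[(3E)-5-hydroxy-4-methylpent-3-en-1-yl]-2-methyloxiran-2-yl]methanol | OC/C(C)=C/CC[C@H]1O[C@]1(C)CO | intermediate
27 | [(2R,3R)-3-[(3E)-5-bromo-4-methylpent-3-en-1-yl]-2-methyloxiran-2-yl]methanol | BrC/C(C)=C/CC[C@H]1O[C@]1(C)CO | intermediate
28 | [(2S,6S)-2,6,7-trimethyl-3-methylideneoct-7-en-1-yl]magnesium bromide | Br[Mg]C[C@@H](C)C(=C)CC[C@H](C)C(C)=C | intermediate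
29 | chloromagnesium alkoxide of 27 | BrC/C(C)=C/CC[C@H]1O[C@]1(C)CO[Mg]Cl | intermediate
30 | [(2R,3R)-2-methyl-3-[(3E,7R,11S)-4,7,11,12-tetramethyl-8-methylidenetrideca-3,12-dien-1-yl]oxiran-2-yl]methanol | C=C(CC[C@H](C)C(=C)C)[C@H](C)CC/C(C)=C/CC[C@H]1O[C@]1(C)CO | intermediate
31 | [(2R,3R)-2-methyl-3-[(3E,7R,11S)-4,7,11,12-tetramethyl-8-methylidenetrideca-3,12-dien-1-yl]oxiran-2-yl]methyl trifluoromethanesulfonate | C=C(CC[C@H](C)C(=C)C)[C@H](C)CC/C(C)=C/CC[C@H]1O[C@]1(C)COS(=O)(=O)C(F)(F)F | intermediate
32 | [(2S)-2,7-dimethyl-3-methylideneoct-6-en-1-yl]magnesium bromide | Br[Mg]C[C@@H](C)C(=C)CCC=C(C)C | intermediate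
33 | (2R,3R)-2-[(3R)-3,8-dimethyl-4-methylidenenon-7-en-1-yl]-2-methyl-3-[(3E,7R,11S)-4,7,11,12-tetramethyl-8-methylidenetrideca-3,12-dien-1-yl]oxirane | C=C(CC[C@H](C)C(=C)C)[C@H](C)CC/C(C)=C/CC[C@H]1O[C@]1(C)CC[C@@H](C)C(=C)CCC=C(C)C | target

**Step count and risks**
Total: 17 steps. Longest linear sequence: 10 steps (1–7, then 15, 16, 17).

Step 2 (the proposed new allylboration; steps 6 and 9 depend on the same reaction). Formaldehyde gives the acid no substituent to grip, so the enantioselectivity is unknown and may be low, and the uncatalysed addition may compete. The fallback uses known chemistry and sets out from 3. Uncatalysed allylboration with paraformaldehyde in toluene at 50 °C gives the racemic borate ester F1, which is hydrolysed to racemic 2,3-dimethylbut-3-en-1-ol F2. Kinetic resolution with lipase PS (Burkholderia cepacia) and vinyl acetate acylates the S enantiomer faster (empirical rule for 2-methyl primary alcohols) to give (S)-2,3-dimethylbut-3-en-1-yl acetate F3. Run past 60 % conversion, it leaves the unreacted alcohol as 6 in high ee, where the route is rejoined.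

Step 4. The tosylate carries a tertiary allylic β-hydrogen, so E2 to 2,3-dimethylbutadiene can compete, and the potassium reagent can oligomerise isoprene. The fallback reverses the polarity and sets out from 7. LiBr in acetone gives (R)-4-bromo-2,3-dimethylbut-1-ene F4, and Mg in THF gives the Grignard reagent F5. Separately, commercial 3-methyl-2,5-dihydrothiophene 1,1-dioxide is brominated (NBS, dibenzoyl peroxide) to 3-(bromomethyl)-2,5-dihydrothiophene 1,1-dioxide F6, which loses SO2 on heating to give 2-(bromomethyl)buta-1,3-diene F7. Coupling of F5 with F7 under Li2CuCl4 catalysis (SN2 and SN2′ give the same product) returns to the route at 9.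

Step 17. Substitution at the CH2 next to the quaternary oxirane carbon may lose to epoxide opening or to bromide attack on the triflate. The fallback replaces the organocopper coupling by sulfone alkylation and sets out from 20. PhSO2Na in DMF gives [(2S)-2,7-dimethyl-3-methylideneoct-6-en-1-yl]sulfonylbenzene F8, and n-BuLi in THF at −78 °C gives the lithio sulfone F9. Alkylation with triflate 31 (THF/DMPU, −78 °C) gives the C8-phenylsulfonyl derivative of the target F10 as a mixture of epimers at the sulfonyl carbon. Sodium amalgam (Na/Hg) with Na2HPO4 in MeOH at −20 °C removes the sulfonyl group and returns to the route at 33.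

**Further compounds**
F1 | step 2 | racemic 2-[(2,3-dimethylbut-3-en-1-yl)oxy]-4,4,5,5-tetramethyl-1,3,2-dioxaborolane | CC1(C)OB(OCC(C)C(C)=C)OC1(C)C
F2 | step 2 | racemic 2,3-dimethylbut-3-en-1-ol | OCC(C)C(C)=C
F3 | step 2 | (S)-2,3-dimethylbut-3-en-1-yl acetate | CC(=O)OC[C@@H](C)C(C)=C
F4 | step 4 | (R)-4-bromo-2,3-dimethylbut-1-ene | BrC[C@H](C)C(C)=C
F5 | step 4 | [(2R)-2,3-dimethylbut-3-en-1-yl]magnesium bromide | Br[Mg]C[C@H](C)C(C)=C
F6 | step 4 | 3-(bromomethyl)-2,5-dihydrothiophene 1,1-dioxide | BrCC1=CCS(=O)(=O)C1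
F7 | step 4 | 2-(bromomethyl)buta-1,3-diene | BrCC(=C)C=C
F8 | step 17 | [(2S)-2,7-dimethyl-3-methylideneoct-6-en-1-yl]sulfonylbenzene | O=S(=O)(C[C@@H](C)C(=C)CCC=C(C)C)c1ccccc1
F9 | step 17 | lithio derivative of F8 (lithium on the sulfonyl-bearing carbon) | [Li]C([C@@H](C)C(=C)CCC=C(C)C)S(=O)(=O)c1ccccc1
F10 | step 17 | C8-phenylsulfonyl derivative of the target (epimers at C8) | C=C(CC[C@H](C)C(=C)C)[C@H](C)CC/C(C)=C/CC[C@H]1O[C@]1(C)CC([C@@H](C)C(=C)CCC=C(C)C)S(=O)(=O)c1ccccc1
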